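The time is the same in the vessels below, 50 s, but not every portion of the mixture stands that long.

all flasks: catalyst 0.53 mol%
- grey: starting material 0.25 M; one stirred flow tank at steady state, fed with the mixture as stated, mean residence time 50 s
- red: starting material 0.25 M; a tube with plug flow, the mixed feed as stated, residence time 50 s; time 50 s
- green: starting material 0.25 M (fed, over 40.0 s); all but starting material at the start; starting material goes in evenly over 40.0 s, the run ends at 50 s; time 50 s
- ochre: starting material 0.25 M; a closed flask charged with all of it at once and left for 50 s; time 50 s

    starting material → intermediate (k1 = 0.083 s⁻¹)
    catalyst + intermediate → catalyst + target (k2 = 730 M⁻¹ s⁻¹)
    target → over-reaction product (k3 = 0.096 s⁻¹)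
    catalyst ⇌ dormant form (K4 = 0.47, k4 = 0.13 s⁻¹)

- the stated concentrations are those of everything mixed, before any reaction; amounts are the same in each set-up
- the feed brings no volume worth counting
- run time (red): 50 s

* the set-up with the highest amount of target at the outlet or at the end, in percent of the starting material put in ("none" if the first two lie within 2 percentage points) (grey / red / green / ochre / none)
* amount of target at the outlet or at the end, in percent of the starting material put in, grey
* amount of target at the outlet or at the end, in percent of the starting material put in, red
* amount of target at the outlet or at the end, in percent of the starting material put in, green
* amount of target at the outlet or at the end, in percent of the starting material put in, ochre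

Two chemists dispute step 2. The first looks at the loading of 0.53 mol%. In green, catalyst and dormant form relax with a half-life of 1.70 s, shorter than the 8.4 s of starting material, so she counts 68.0 % of the catalyst as active from early on. On ochre's full charge, starting material makes intermediate at 0.0208 M s⁻¹, which asks of each active catalyst a turnover rate of 23.0 s⁻¹. She therefore expects intermediate to queue before step 2, the rate-limiting step in her view, and target to come late.

The second chemist answers that step 2, as written, has no ceiling: its rate is its constant times catalyst times intermediate, so a longer queue is served faster. With the catalyst steady, step 2 is pseudo-first-order with constant 0.658 s⁻¹, larger than the 0.083 s⁻¹ of step 1. Now divide the making of intermediate by its removal, and time drops out. Once starting material falls at its own constant in a closed flask, intermediate stands to starting material as step 1's constant to the difference of the two constants, 0.144. This intermediate per unit of starting material is the hold-up ratio. I side with the second chemist, because the ratio is small, but my reckoning stops there and gives no figure for target.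

The forecast takes the second side, with 13.5 % for grey, 5.35 % for red, 19.5 % for green and 5.35 % for ochre, so green is best, since “the 40 s dosing keeps the average age lowest”.

The simulation gives 13.5 % for grey, 5.36 % for red, 19.6 % for green and 5.36 % for ochre, so green is best.

At the end of ochre, intermediate stands at 0.228 % against 1.58 % of starting material, a reading of 0.144 beside the reckoned 0.144. The first chemist's region lies at thin charges: with the loading held in mol%, ochre's target has moved by 5 points at 0.0357 M, where step 2's constant, reckoned as before, is 0.0940 s⁻¹ against 0.083 s⁻¹. For the same flask as green at 0.10 M, the constant is 0.263 s⁻¹ and the ratio 0.461, so once the feed has stopped, the 12.7 % of starting material left at the end should carry about 5.85 % of intermediate. That flask holds 5.52 %, with target at 20.5 %.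

The constants used here stand for no real mixture; no experiment stands behind them.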